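**Retrosynthetic overview**
1. Target 8 ⇒ desilylation and trans-selective enolate benzylation of the (R)-β-benzyl-γ-butyrolactone 4 with 3,4,5-trimethoxybenzyl bromide 5 (C3 set by substrate control).
2. Lactone 4 ⇒ enantioselective carbene-catalysed homoenolate hydroxymethylation/lactonisation of enal 3 with formaldehyde (C4 set by the catalyst; new method).
3. Enal 3 ⇒ cross-metathesis of the silyl-protected allylarene 2 with crotonaldehyde; 2 ⇒ commercial 4-allyl-2,6-dimethoxyphenol 1.
4. Ring order: both arenes are bought; the lactone, the only ring made, is closed in step 3.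

Assumption: the sense of induction in step 3 is predicted from the usual face-shielding model of aminoindanol triazolium catalysts, not known. It is checked on the first run (chiral HPLC and rotation of 4), and the commercial (5aR,10bS) antipode of the precatalyst is used instead if the (S)-lactone forms.

**Step 1**
Reactants: 1 4-allyl-2,6-dimethoxyphenol
Product: 2 (4-allyl-2,6-dimethoxyphenoxy)triisopropylsilane
Conditions: iPr3SiCl (1.2 equiv), imidazole (2.5 equiv), DMF, 40 °C
Reagents that add atoms: triisopropylsilyl chloride, CC(C)[Si](Cl)(C(C)C)C(C)C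
Why: Phenol silylation (silyl ether formation via the silylimidazolium) masks the acidic OH, which would otherwise protonate the homoenolate and be acylated in step 3 and be O-benzylated in step 4; no stereocenter is formed.

**Step 2**
Reactants: 2 (4-allyl-2,6-dimethoxyphenoxy)triisopropylsilane
Product: 3 (E)-4-[3,5-dimethoxy-4-(triisopropylsilyloxy)phenyl]but-2-enal
Conditions: crotonaldehyde (5 equiv), second-generation Hoveyda–Grubbs catalyst RuCl2(H2IMes)(=CH-C6H4-2-OiPr) (3 mol %), 1,4-benzoquinone (10 mol %), CH2Cl2, 40 °C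
Reagents that add atoms: crotonaldehyde, C/C=C/C=O
Why: Olefin cross-metathesis of a terminal allylarene with the electron-poor enal gives the E cross product selectively and is driven by loss of propene, while benzoquinone suppresses Ru–H migration of the allyl double bond into conjugation with the arene; no stereocenter is formed.

**Step 3**
Reactants: 3 (E)-4-[3,5-dimethoxy-4-(triisopropylsilyloxy)phenyl]but-2-enal
Product: 4 (R)-4-[3,5-dimethoxy-4-(triisopropylsilyloxy)benzyl]dihydrofuran-2(3H)-one
Conditions: (5aS,10bR)-2-mesityl-5a,10b-dihydro-4H,6H-indeno[2,1-b][1,2,4]triazolo[4,3-d][1,4]oxazin-2-ium chloride (10 mol %), iPr2NEt (20 mol %), dry paraformaldehyde (3 equiv CH2O), 4 Å MS, THF, 40 °C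
Reagents that add atoms: formaldehyde (charged as paraformaldehyde), C=O
Why: Proposed new method: the free carbene adds to the aldehyde of 3 to give the extended Breslow intermediate (a homoenolate), whose β-carbon attacks formaldehyde on the face left open by the indane wall of the catalyst and so sets C4; tautomerisation to the acyl azolium and 5-exo O-acylation by the new alkoxide then close the lactone and release the carbene, the closest known reaction type being the carbene-catalysed homoenolate [3+2] annulation of β-aryl enals with aryl aldehydes or activated ketones, here extended to formaldehyde (slowly released from the polymer to limit formoin reaction and catalyst sequestration) and to a β-alkyl enal with acidic γ-hydrogens (hence the weak amine base).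

**Step 4**
Reactants: 4 (R)-4-[3,5-dimethoxy-4-(triisopropylsilyloxy)benzyl]dihydrofuran-2(3H)-one; 5 3,4,5-trimethoxybenzyl bromide
Product: 8 (3R,4R)-4-(4-hydroxy-3,5-dimethoxybenzyl)-3-(3,4,5-trimethoxybenzyl)dihydrofuran-2(3H)-one, via lithium enolate 6 (not isolated), via silyl-protected trans-lactone 7 (not isolated)
Conditions: LiN(SiMe3)2 (1.1 equiv), THF, −78 °C; 5 (1.1 equiv), DMPU (2 equiv), −78 to −30 °C; then AcOH (2.5 equiv), Bu4NF (3 equiv), 0 °C to rt
Reagents that add atoms: none
Why: Lactone enolate alkylation (SN2 benzylation) takes place on the enolate face anti to the C4 benzyl group and sets C3 as R (the trans and also thermodynamic isomer), and fluoride desilylation buffered with AcOH then frees the phenol in the same flask without O-benzylation or epimerisation.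

**Compound list**
1 | 4-allyl-2,6-dimethoxyphenol | C=CCc1cc(OC)c(O)c(OC)c1 | starting material
2 | (4-allyl-2,6-dimethoxyphenoxy)triisopropylsilane | C=CCc1cc(OC)c(O[Si](C(C)C)(C(C)C)C(C)C)c(OC)c1 | intermediate
3 | (E)-4-[3,5-dimethoxy-4-(triisopropylsilyloxy)phenyl]but-2-enal | O=C/C=C/Cc1cc(OC)c(O[Si](C(C)C)(C(C)C)C(C)C)c(OC)c1 | intermediate
4 | (R)-4-[3,5-dimethoxy-4-(triisopropylsilyloxy)benzyl]dihydrofuran-2(3H)-one | COc1cc(C[C@H]2COC(=O)C2)cc(OC)c1O[Si](C(C)C)(C(C)C)C(C)C | intermediate
5 | 3,4,5-trimethoxybenzyl bromide | COc1cc(CBr)cc(OC)c1OC | starting material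
6 | lithium enolate of 4 (4R) | COc1cc(C[C@H]2COC([O-])=C2)cc(OC)c1O[Si](C(C)C)(C(C)C)C(C)C.[Li+] | intermediate
7 | (3R,4R)-4-[3,5-dimethoxy-4-(triisopropylsilyloxy)benzyl]-3-(3,4,5-trimethoxybenzyl)dihydrofuran-2(3H)-one | COc1cc(C[C@H]2COC(=O)[C@@H]2Cc2cc(OC)c(OC)c(OC)c2)cc(OC)c1O[Si](C(C)C)(C(C)C)C(C)C | intermediate
8 | (3R,4R)-4-(4-hydroxy-3,5-dimethoxybenzyl)-3-(3,4,5-trimethoxybenzyl)dihydrofuran-2(3H)-one | COc1cc(C[C@H]2COC(=O)[C@@H]2Cc2cc(OC)c(OC)c(OC)c2)cc(OC)c1O | target

**Step count**
Total steps: 4. Longest linear sequence: 4 (1 → 2 → 3 → 4 → 8).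

**Steps most likely to fail, with fallbacks**

Step 3 (the proposed new annulation). The risks are formoin chemistry or catalyst sequestration by formaldehyde, γ-deprotonation of 3 with drift of the double bond towards the arene, redox esterification instead of C–C bond formation, and insufficient ee. The fallback uses known enamine catalysis; it sets out from 2 and comes back at 4. Hydroboration of 2 with 9-BBN in THF and oxidation with NaBO3 gives 3-[3,5-dimethoxy-4-(triisopropylsilyloxy)phenyl]propan-1-ol F1. Dess–Martin oxidation in CH2Cl2 gives 3-[3,5-dimethoxy-4-(triisopropylsilyloxy)phenyl]propanal F2. Michael addition of F2 to nitroethylene, catalysed by (S)-α,α-diphenylprolinol trimethylsilyl ether (5 mol %) with 3-nitrobenzoic acid in toluene at 3 °C, gives (R)-2-[3,5-dimethoxy-4-(triisopropylsilyloxy)benzyl]-4-nitrobutanal F3; the electrophile approaches the anti-E-enamine on the face away from the diarylsilyloxymethyl group. NaBH4 in MeOH at 0 °C gives (R)-2-[3,5-dimethoxy-4-(triisopropylsilyloxy)benzyl]-4-nitrobutan-1-ol F4. NaNO2 and AcOH in DMSO at 35 °C oxidise the primary nitro group to the carboxylic acid, and the γ-hydroxy acid closes to 4 on acidic work-up. The carbon that was the aldehyde α-carbon becomes C4 with unchanged geometry, so (R)-F3 maps onto (R)-4.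

Step 2 (cross-metathesis). The risks are isomerisation of the allylarene to the propenylarene, homodimerisation, and handling losses of the base-sensitive enal. The fallback replaces metathesis by olefination; it sets out from 2 and comes back at 3. Ozonolysis of 2 (O3, CH2Cl2/MeOH, −78 °C, then Me2S) gives 2-[3,5-dimethoxy-4-(triisopropylsilyloxy)phenyl]acetaldehyde F5. This is used at once in a Wittig reaction with (triphenylphosphoranylidene)acetaldehyde (Ph3P=CHCHO, 1.05 equiv, toluene, 60 °C), which gives the E-enal 3.

Step 4 (one-flask benzylation and desilylation). The risks are sluggish or double alkylation with the electron-rich, labile benzyl bromide and incomplete desilylation in the presence of lithium salts. The fallback replaces alkylation by aldol addition and hydrogenolysis; it sets out from 4 and comes back at 7, which is then isolated. The enolate of 4 (LiN(SiMe3)2, THF, −78 °C) is added to 3,4,5-trimethoxybenzaldehyde (COc1cc(C=O)cc(OC)c1OC) to give (3S,4R)-4-[3,5-dimethoxy-4-(triisopropylsilyloxy)benzyl]-3-[hydroxy(3,4,5-trimethoxyphenyl)methyl]dihydrofuran-2(3H)-one F6 as a mixture of carbinol epimers, trans on the ring. Hydrogenolysis of the benzylic hydroxyl (H2 1 atm, Pd/C, AcOH with a trace of HClO4, rt) gives 7. A separate treatment with Bu4NF and AcOH in THF gives 8.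

**Further compounds**
F1 | step 3 | 3-[3,5-dimethoxy-4-(triisopropylsilyloxy)phenyl]propan-1-ol | OCCCc1cc(OC)c(O[Si](C(C)C)(C(C)C)C(C)C)c(OC)c1
F2 | step 3 | 3-[3,5-dimethoxy-4-(triisopropylsilyloxy)phenyl]propanal | O=CCCc1cc(OC)c(O[Si](C(C)C)(C(C)C)C(C)C)c(OC)c1
F3 | step 3 | (R)-2-[3,5-dimethoxy-4-(triisopropylsilyloxy)benzyl]-4-nitrobutanal | COc1cc(C[C@H](CC[N+](=O)[O-])C=O)cc(OC)c1O[Si](C(C)C)(C(C)C)C(C)C
F4 | step 3 | (R)-2-[3,5-dimethoxy-4-(triisopropylsilyloxy)benzyl]-4-nitrobutan-1-ol | COc1cc(C[C@H](CC[N+](=O)[O-])CO)cc(OC)c1O[Si](C(C)C)(C(C)C)C(C)C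
F5 | step 2 | 2-[3,5-dimethoxy-4-(triisopropylsilyloxy)phenyl]acetaldehyde | O=CCc1cc(OC)c(O[Si](C(C)C)(C(C)C)C(C)C)c(OC)c1
F6 | step 4 | (3S,4R)-4-[3,5-dimethoxy-4-(triisopropylsilyloxy)benzyl]-3-[hydroxy(3,4,5-trimethoxyphenyl)methyl]dihydrofuran-2(3H)-one (carbinol epimers) | COc1cc(C[C@H]2COC(=O)[C@@H]2C(O)c2cc(OC)c(OC)c(OC)c2)cc(OC)c1O[Si](C(C)C)(C(C)C)C(C)C
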